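**Retrosynthetic overview**
1. The last C–C bond made joins C5 of the benzene ring to the exocyclic CH(CH3)O carbon. An aryl iodide (iodine on C5) and 1-chloroethyl (2R)-2-methylbutanoate are united by an enantioconvergent nickel-catalysed reductive cross-electrophile coupling. This forms the bond, sets the (R) benzylic centre and brings in the 2-methylbutanoate, so the two different esters never have to be told apart.
2. Enabling feature: the exocyclic carbon bears CH3 and an acyloxy oxygen, so it sits at the aldehyde oxidation level (acetaldehyde plus acid chloride give the chloro ester) and gives an oxygen-stabilised, prochiral radical. C5 lies para to ring oxygen O1 and is carried as a plain sp2 C–I from 5-iodosalicylaldehyde.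
3. Ring order: the benzene ring is bought. The dihydrofuran ring is the only ring made, by C2–C3 bond formation in a proline-catalysed 5-enolexo aldol of the O-acetonyl salicylaldehyde, which sets the cis C2/C3 pair.
4. Ketone methylenation gives the isopropenyl group and O3 is acylated with isovaleryl chloride. The acrolein is revealed last by allylic oxidation of the isopropenyl CH3, which is kept reduced through the radical coupling.

Key step: step 6

Remark: the acyl group on the benzylic oxygen as drawn is (R)-2-methylbutanoyl, and (2R)-2-methylbutanoic acid is taken as a purchasable single enantiomer. The sense of induction of the nickel ligand in step 6 is to be confirmed on 4-iodoanisole before 7 is committed.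

**Step 1**
Reactants: 1 2-hydroxy-5-iodobenzaldehyde; 2 chloroacetone
Product: 3 5-iodo-2-(2-oxopropoxy)benzaldehyde
Conditions: K2CO3 (1.5 equiv), KI (cat.), acetone, rt
Reagents that add atoms: none
Why: Williamson ether synthesis in which the phenoxide displaces chloride from the α-chloro ketone (iodide catalysis of Finkelstein type), while room temperature and a mild carbonate base keep the product from Rap–Stoermer cyclodehydration; no stereocentre is formed.

**Step 2**
Reactants: 3 5-iodo-2-(2-oxopropoxy)benzaldehyde
Product: 4 1-[(2S,3R)-3-hydroxy-5-iodo-2,3-dihydro-1-benzofuran-2-yl]ethan-1-one (cis)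
Conditions: (S)-proline (30 mol%), DMF, rt
Reagents that add atoms: none
Why: Proline-catalysed intramolecular 5-enolexo aldol reaction (enamine catalysis) closes the dihydrofuran ring through the C2–C3 bond; the carboxylic acid of (S)-proline hydrogen-bonds the tethered aldehyde and delivers it to the enamine face on its own side while the short O1–aryl tether forces the aryl group and O1 to eclipse, which should set C2 and C3 together as the cis (2S,3R) pair (sense to be verified by correlation, with (R)-proline as the remedy if it is reversed; crystallisation of the iodide should upgrade enantiomeric purity).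

**Step 3**
Reactants: 4 1-[(2S,3R)-3-hydroxy-5-iodo-2,3-dihydro-1-benzofuran-2-yl]ethan-1-one
Product: 5 (2R,3R)-5-iodo-2-(prop-1-en-2-yl)-2,3-dihydro-1-benzofuran-3-ol (cis)
Conditions: Zn, CH2Br2, TiCl4, THF (reagent pre-formed, −40 → 5 °C); then 4, CH2Cl2, 0 °C → rt
Reagents that add atoms: dibromomethane, BrCBr
Why: Takai–Lombardo methylenation, whose non-basic Zn/Ti gem-dimetallic methylene reagent olefinates the ketone without enolising C2 and tolerates the free hydroxyl, so the cis C2/C3 relationship is retained (the C2 descriptor changes from S to R only through the change in CIP priorities).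

**Step 4**
Reactants: 5 (2R,3R)-5-iodo-2-(prop-1-en-2-yl)-2,3-dihydro-1-benzofuran-3-ol; 6 3-methylbutanoyl chloride
Product: 7 (2R,3R)-5-iodo-2-(prop-1-en-2-yl)-2,3-dihydro-1-benzofuran-3-yl 3-methylbutanoate
Conditions: pyridine, DMAP (cat.), CH2Cl2, 0 °C
Reagents that add atoms: none
Why: DMAP-catalysed acylation (nucleophilic acyl transfer) of the secondary benzylic alcohol occurs at oxygen with retention at C3, and with the ketone gone C2–H is no longer acidic enough for aromatising elimination.

**Step 5**
Reactants: 8 (2R)-2-methylbutanoic acid; 9 acetaldehyde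
Product: 11 1-chloroethyl (2R)-2-methylbutanoate (both epimers at the chlorinated carbon), via (2R)-2-methylbutanoyl chloride 10 (not isolated)
Conditions: (COCl)2, DMF (cat.), CH2Cl2, 0 °C → rt; then 9, ZnCl2 (2 mol%), −10 °C → rt; distillation under reduced pressure
Reagents that add atoms: oxalyl chloride, ClC(=O)C(Cl)=O
Why: Acid chloride formation under Vilsmeier-type catalysis followed by ZnCl2-catalysed addition of the acyl chloride across the aldehyde C=O (the standard preparation of 1-chloroalkyl esters) is base-free, so the α-stereocentre of the acid is preserved, while the new chlorinated carbon forms as both epimers, which is of no consequence because step 6 erases it.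

**Step 6**
Reactants: 7 (2R,3R)-5-iodo-2-(prop-1-en-2-yl)-2,3-dihydro-1-benzofuran-3-yl 3-methylbutanoate; 11 1-chloroethyl (2R)-2-methylbutanoate (1.8 equiv)
Product: 12 (1R)-1-[(2R,3R)-3-(3-methylbutanoyloxy)-2-(prop-1-en-2-yl)-2,3-dihydro-1-benzofuran-5-yl]ethyl (2R)-2-methylbutanoate
Conditions: NiBr2·glyme (10 mol%), (4S,4'S)-4,4'-di(heptan-4-yl)-4,4',5,5'-tetrahydro-2,2'-bioxazole (12 mol%), Mn powder (3 equiv), NaI (0.5 equiv), TMSCl (0.1 equiv), DMA, 0 °C
Reagents that add atoms: none
Why: Ligated zerovalent nickel inserts into the C5–I bond of 7, a monovalent nickel species abstracts chlorine from either epimer of 11 to give the same planar, oxygen-stabilised 1-acyloxyethyl radical, the aryl–nickel species captures this radical, and reductive elimination from trivalent nickel forges the C5–CH bond while Mn returns nickel to the low-valent state. The closest known reaction type is the nickel-catalysed enantioconvergent cross-coupling of racemic 1-haloalkyl esters, together with the asymmetric reductive cross-electrophile arylation of secondary α-heteroatom-substituted alkyl chlorides with aryl iodides. No ring is closed in this step. The single new stereocentre, the benzylic carbon (R), should be set under catalyst control by the C2-symmetric bis(oxazoline) ligand during radical capture and reductive elimination, with the ester carbonyl as a secondary binding point; the stereocentres of 7 and the acyl stereocentre of 11 are too remote to interfere, and the ligand antipode is used should the model coupling show the opposite sense. The step needs cross- over homo-coupling selectivity, which the different activation modes of the sp2 C–I bond (two-electron oxidative addition) and the sp3 C–Cl bond (halogen abstraction) secure, and chemoselectivity over the allylic C2–O1 ether, the benzylic C3 ester and the isopropenyl group, which should hold because C–I insertion is far faster than C–O ionisation at 0 °C and the nucleophilic radical does not add to an unactivated 1,1-disubstituted alkene. The acrolein is deliberately still at the methyl oxidation level, since an enal would trap the radical by conjugate addition.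

**Step 7**
Reactants: 12 (1R)-1-[(2R,3R)-3-(3-methylbutanoyloxy)-2-(prop-1-en-2-yl)-2,3-dihydro-1-benzofuran-5-yl]ethyl (2R)-2-methylbutanoate
Product: 14 (1R)-1-[(2R,3R)-3-(3-methylbutanoyloxy)-2-(3-oxoprop-1-en-2-yl)-2,3-dihydro-1-benzofuran-5-yl]ethyl (2R)-2-methylbutanoate (target), via allylic alcohol 13 (not isolated)
Conditions: SeO2 (0.3 equiv), tBuOOH (3 equiv), CH2Cl2, 0 °C → rt; then MnO2 (excess), CH2Cl2, rt
Reagents that add atoms: selenium dioxide, O=[Se]=O; tert-butyl hydroperoxide, CC(C)(C)OO
Why: Catalytic SeO2/tBuOOH allylic oxidation (ene reaction followed by [2,3]-sigmatropic shift) should hydroxylate the methyl group of the 1,1-disubstituted alkene in preference to the hindered C2–H methine, and MnO2 then dehydrogenates the primary allylic alcohol selectively under neutral conditions that touch neither the esters nor the γ-acidic C2–H, so no stereocentre is disturbed.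

**Compound list**
1 | 2-hydroxy-5-iodobenzaldehyde (5-iodosalicylaldehyde) | O=Cc1cc(I)ccc1O | starting material
2 | chloroacetone (1-chloropropan-2-one) | CC(=O)CCl | starting material
3 | 5-iodo-2-(2-oxopropoxy)benzaldehyde | CC(=O)COc1ccc(I)cc1C=O | intermediate
4 | 1-[(2S,3R)-3-hydroxy-5-iodo-2,3-dihydro-1-benzofuran-2-yl]ethan-1-one | CC(=O)[C@H]1Oc2ccc(I)cc2[C@H]1O | intermediate
5 | (2R,3R)-5-iodo-2-(prop-1-en-2-yl)-2,3-dihydro-1-benzofuran-3-ol | C=C(C)[C@H]1Oc2ccc(I)cc2[C@H]1O | intermediate
6 | 3-methylbutanoyl chloride (isovaleryl chloride) | CC(C)CC(Cl)=O | starting material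
7 | (2R,3R)-5-iodo-2-(prop-1-en-2-yl)-2,3-dihydro-1-benzofuran-3-yl 3-methylbutanoate | C=C(C)[C@H]1Oc2ccc(I)cc2[C@H]1OC(=O)CC(C)C | intermediate
8 | (2R)-2-methylbutanoic acid | CC[C@@H](C)C(O)=O | starting material
9 | acetaldehyde | CC=O | starting material
10 | (2R)-2-methylbutanoyl chloride | CC[C@@H](C)C(Cl)=O | intermediate
11 | 1-chloroethyl (2R)-2-methylbutanoate (both epimers at the chlorinated carbon) | CC[C@@H](C)C(=O)OC(C)Cl | intermediate
12 | (1R)-1-[(2R,3R)-3-(3-methylbutanoyloxy)-2-(prop-1-en-2-yl)-2,3-dihydro-1-benzofuran-5-yl]ethyl (2R)-2-methylbutanoate | C=C(C)[C@H]1Oc2ccc([C@@H](C)OC(=O)[C@H](C)CC)cc2[C@H]1OC(=O)CC(C)C | intermediate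
13 | (1R)-1-[(2R,3R)-2-(3-hydroxyprop-1-en-2-yl)-3-(3-methylbutanoyloxy)-2,3-dihydro-1-benzofuran-5-yl]ethyl (2R)-2-methylbutanoate | C=C(CO)[C@H]1Oc2ccc([C@@H](C)OC(=O)[C@H](C)CC)cc2[C@H]1OC(=O)CC(C)C | intermediate
14 | (1R)-1-[(2R,3R)-3-(3-methylbutanoyloxy)-2-(3-oxoprop-1-en-2-yl)-2,3-dihydro-1-benzofuran-5-yl]ethyl (2R)-2-methylbutanoate | C=C(C=O)[C@H]1Oc2ccc([C@@H](C)OC(=O)[C@H](C)CC)cc2[C@H]1OC(=O)CC(C)C | target

**Step count and risks**
Total step count: 7. Longest linear sequence: 6 steps (steps 1, 2, 3, 4, 6 and 7, from 1).

Steps most likely to fail: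

1. Step 6. What may go wrong: homocoupling or protodeiodination of the aryl–nickel intermediate, β-hydride elimination of the alkyl–nickel species to a vinyl ester, or poor facial discrimination in the radical capture so that both epimers at the benzylic carbon form. The fallback sets out from 7 and returns at 12. Iodine–magnesium exchange of 7 with iPrMgCl·LiCl (THF, −40 °C, where the ester should survive) and acylation with N-methoxy-N-methylacetamide should give (2R,3R)-5-acetyl-2-(prop-1-en-2-yl)-2,3-dihydro-1-benzofuran-3-yl 3-methylbutanoate F1. Noyori asymmetric transfer hydrogenation with RuCl[(R,R)-TsDPEN](p-cymene) in HCO2H/Et3N should reduce the aryl methyl ketone to (2R,3R)-5-[(1R)-1-hydroxyethyl]-2-(prop-1-en-2-yl)-2,3-dihydro-1-benzofuran-3-yl 3-methylbutanoate F2 without touching the isopropenyl group. Steglich esterification of F2 with acid 8 (N,N'-diisopropylcarbodiimide, DMAP cat., CH2Cl2, 0 °C) then gives 12.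

2. Step 7. What may go wrong: acid-promoted ionisation of the two benzylic esters with aromatising loss of the C3 ester, or an ene reaction that stalls or is misdirected, on the fully assembled molecule. The fallback sets out from 7 and returns at 13; it moves the allylic oxidation ahead of the coupling, where no para-alkoxybenzylic ester is present. Compound 7 is treated with catalytic SeO2/tBuOOH (CH2Cl2, rt; any enal returned to the alcohol by Luche reduction, NaBH4/CeCl3·7H2O) to give (2R,3R)-2-(3-hydroxyprop-1-en-2-yl)-5-iodo-2,3-dihydro-1-benzofuran-3-yl 3-methylbutanoate F3. Silylation (TBSCl, imidazole, DMF) gives (2R,3R)-2-[3-(tert-butyldimethylsilyloxy)prop-1-en-2-yl]-5-iodo-2,3-dihydro-1-benzofuran-3-yl 3-methylbutanoate F4. Coupling of F4 with 11 under the conditions of step 6 gives (1R)-1-[(2R,3R)-2-[3-(tert-butyldimethylsilyloxy)prop-1-en-2-yl]-3-(3-methylbutanoyloxy)-2,3-dihydro-1-benzofuran-5-yl]ethyl (2R)-2-methylbutanoate F5. HF·pyridine (THF, 0 °C) frees the alcohol 13, now isolated, and MnO2 as in the second stage of step 7 gives 14.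

3. Step 3. What may go wrong: Lewis-acid-promoted dehydration of the β-hydroxy ketone to the aromatic 2-acetylbenzofuran, or retro-aldol ring opening with epimerisation at C2, before methylene transfer occurs. The fallback sets out from 4 and returns at 5; it replaces the titanium methylene reagent by carbonyl addition and elimination. Compound 4 is silylated (TESCl, imidazole, DMF, 0 °C) to 1-[(2S,3R)-5-iodo-3-(triethylsilyloxy)-2,3-dihydro-1-benzofuran-2-yl]ethan-1-one F6. The weakly basic organocerium reagent from Me3SiCH2MgCl and CeCl3 (THF, −78 °C) should add to the enolisable ketone to give 2-[(2S,3R)-5-iodo-3-(triethylsilyloxy)-2,3-dihydro-1-benzofuran-2-yl]-1-(trimethylsilyl)propan-2-ol F7 (both carbinol epimers). Aqueous HF in MeCN (0 °C) effects the Peterson elimination and removes the triethylsilyl group in the same operation, returning 5.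

**Further compounds**
F1 | step 6 | (2R,3R)-5-acetyl-2-(prop-1-en-2-yl)-2,3-dihydro-1-benzofuran-3-yl 3-methylbutanoate | C=C(C)[C@H]1Oc2ccc(C(C)=O)cc2[C@H]1OC(=O)CC(C)C
F2 | step 6 | (2R,3R)-5-[(1R)-1-hydroxyethyl]-2-(prop-1-en-2-yl)-2,3-dihydro-1-benzofuran-3-yl 3-methylbutanoate | C=C(C)[C@H]1Oc2ccc([C@@H](C)O)cc2[C@H]1OC(=O)CC(C)C
F3 | step 7 | (2R,3R)-2-(3-hydroxyprop-1-en-2-yl)-5-iodo-2,3-dihydro-1-benzofuran-3-yl 3-methylbutanoate | C=C(CO)[C@H]1Oc2ccc(I)cc2[C@H]1OC(=O)CC(C)C
F4 | step 7 | (2R,3R)-2-[3-(tert-butyldimethylsilyloxy)prop-1-en-2-yl]-5-iodo-2,3-dihydro-1-benzofuran-3-yl 3-methylbutanoate | C=C(CO[Si](C)(C)C(C)(C)C)[C@H]1Oc2ccc(I)cc2[C@H]1OC(=O)CC(C)C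
F5 | step 7 | (1R)-1-[(2R,3R)-2-[3-(tert-butyldimethylsilyloxy)prop-1-en-2-yl]-3-(3-methylbutanoyloxy)-2,3-dihydro-1-benzofuran-5-yl]ethyl (2R)-2-methylbutanoate | C=C(CO[Si](C)(C)C(C)(C)C)[C@H]1Oc2ccc([C@@H](C)OC(=O)[C@H](C)CC)cc2[C@H]1OC(=O)CC(C)C
F6 | step 3 | 1-[(2S,3R)-5-iodo-3-(triethylsilyloxy)-2,3-dihydro-1-benzofuran-2-yl]ethan-1-one | CC(=O)[C@H]1Oc2ccc(I)cc2[C@H]1O[Si](CC)(CC)CC
F7 | step 3 | 2-[(2S,3R)-5-iodo-3-(triethylsilyloxy)-2,3-dihydro-1-benzofuran-2-yl]-1-(trimethylsilyl)propan-2-ol (both carbinol epimers) | CC(O)(C[Si](C)(C)C)[C@H]1Oc2ccc(I)cc2[C@H]1O[Si](CC)(CC)CC
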